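(All runs come from a simulation from invented constants, and the scatter is random.)

Substrate charged stays counted whatever it becomes, so the readings of the south-west run at 6.00 h leave 58.7% of its charge in something neither reading shows.

| setting | east | south-west | beta | epsilon | eta | delta | alpha |
|---|---|---|---|---|---|---|---|
| substrate | 0.20 M | 0.20 M | 0.20 M | 0.20 M | 0.20 M | 0.20 M | 0.20 M |
| activator | 0.018 M | 0.30 M | 0.0300 M | 0.0600 M | 0.120 M | 0.250 M | 0.500 M |
| remark | run made earlier | run made earlier |  |  |  |  |  |
| time |  |  | 8.0 h | 8.0 h | 8.0 h | 8.0 h | 8.0 h |

- east (time / h: ring / %, substrate / %): 1.00: 1.4, 96.2; 2.50: 0, 94.4; 3.00: 0, 92.1; 5.00: 2.1, 92.1; 6.00: 1.6, 91.6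
- south-west (time / h: ring / %, substrate / %): 0.417: 2.5, 84.6; 0.833: 3.7, 72.3; 1.50: 7.9, 58.6; 3.00: 14.3, 38.9; 6.00: 23.4, 17.9

(each reading ± 1 percentage point)

- amount of ring at the end, in percent of the substrate charged for beta, epsilon, eta, delta, alpha, in this order
- how the row runs (falls all the way / falls, then rises / hardly changes / rises, then falls / rises all the way)

- a reading or a percentage of ring counts all its forms, free or not
- "hardly changes" means that all values lie within two and a half points (for a concentration: within two and a half percent of the largest)

Here is what looks wrong. Take the ring's share of the substrate lost, a selectivity. South-west charges 16.7 times the activator of east, yet at its first reading, at 0.417 h, its share is 16.2%, while east reads 19.0% at 6.00 h. Then, in the same south-west flask, the share between 3.00 h and 6.00 h climbs to 43.3%, higher than at that first reading, while the two substrate readings average 0.0568 M.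

So I take substrate itself as the ring's competitor. That late stretch gives a reading of 0.0434 M for the crossover substrate, the substrate level at which a further loss splits equally between ring and the unread rest. The share is then the crossover over the crossover plus substrate. At east's substrate reading at 6.00 h this gives 19.2%, a figure that owes nothing to east's ring reading.

By this rule, summed over a run, ring as a concentration is the crossover times the natural logarithm of (crossover plus substrate charged) over (crossover plus substrate left). That grows as substrate left falls, and at 6.00 h south-west, with the larger charge of activator, read less substrate than east, so I commit to a rising row. With no substrate left, my reckoning puts a roof at 37.4% of ring.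

The forecast gives 2.5%, 5.2%, 10.8%, 23% and 36%, rises all the way, on the ground that “the share depends on substrate, not activator”. Its top value stands below my roof.

The flasks give 3.23%, 6.43%, 12.5%, 23.1% and 33.2%: rises all the way.

    substrate + activator → activated form (k = 0.0140 L mol⁻¹ min⁻¹)
    activated form → ring (k = 0.190 min⁻¹)
    substrate + activated form → open dimer (k = 2.30 L mol⁻¹ min⁻¹)
    activator + ring ⇌ idle adduct, settled at all times (K = 5.40 L mol⁻¹)

With 3.72% of its substrate left, alpha comes out by the crossover at 34.0% of ring, against 33.2% found. Beta, with 82.5% left, comes out at 3.37%, against 3.23% found. In alpha at 8.00 h the unread rest is open dimer, 62.9%, beside 0.0844% of activated form, and the main reason alpha ends at 33.2% of ring is the path from substrate and activated form to open dimer: the alpha run without that path ends at 86.7% of ring.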